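**Plan**

1. Retrosynthesis (enone ring: C1 = C=O, C2 = carbon bearing the propanoic acid, C3 = carbon bearing the cyclohexyl ring, C6 = carbon bearing CH2OCHO, locant 5 in the systematic names): cut the formate C–O and the C6–CH2O bonds, then the C2–CH(CH3) bond, then read the enone ring as a 3-methoxyphenyl ring. In the cyclohexyl ring, cut both C–CH3 bonds of the gem-dimethyl carbon, restore C=O and C=C, and finally cut the quaternary C–CH2 bond and the ring C=C.
2. Enabling feature: the quaternary carbon holds a methyl group, two ring CH2 groups and sp2 carbon C3, with the gem-dimethyl carbon two bonds away. With the enone ring masked as an anisyl ring this is a 4-aryl-4-methylcyclohex-2-enone lacking only two α′-methyl groups, the product type of a Michael–aldol annulation of a 2-arylpropanal with methyl vinyl ketone.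
3. Forward order: acetophenone 1 is homologated to aldehyde 3; the annulation closes the six-membered carbocycle that becomes the trimethylcyclohexyl ring; dimethylation, hydrogenation and deoxygenation finish that ring; Birch reduction converts the arene into the enone ring; the propanoate is attached at C2 and the oxygenated carbon at C6; formylation and ester cleavage end the route.
4. Stereochemistry: the quaternary centre comes from the chiral amine catalyst of the annulation, the acid α-centre from tert-butyl (R)-lactate by invertive displacement of its triflate, and C6 from a chiral Sc(OTf)3–bipyridine catalyst in the hydroxymethylation.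

Key step: step 3

Assumption: the two chiral catalysts (steps 3 and 11) are used as the enantiomers that give the configurations drawn; both are accessible in either mirror-image form, so the choice would be fixed in a pilot run.

**Route**

Step 1
Reactants: 1 3′-methoxyacetophenone
Product: 2 1-methoxy-3-(1-methoxyprop-1-en-2-yl)benzene (E/Z mixture)
Conditions: Ph3P(CH2OMe)Cl, KOtBu, THF, 0 °C to rt
Reagents that add atoms: (methoxymethyl)triphenylphosphonium chloride, COC[P+](c1ccccc1)(c1ccccc1)c1ccccc1.[Cl-]
Why: Wittig olefination with the non-stabilised methoxymethylene ylide turns the aryl methyl ketone into the one-carbon-homologous enol ether, and the alkene geometry is irrelevant because both isomers hydrolyse to the same aldehyde.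

Step 2
Reactants: 2 1-methoxy-3-(1-methoxyprop-1-en-2-yl)benzene
Product: 3 2-(3-methoxyphenyl)propanal (racemic)
Conditions: 2 M aq HCl, THF, rt
Reagents that add atoms: water, O
Why: Acid-catalysed enol ether hydrolysis (C-protonation, hydration of the oxocarbenium ion, loss of methanol) releases the α-aryl aldehyde, which is racemic by design and is used at once because such aldehydes oxidise and self-condense on standing.

Step 3
Reactants: 3 2-(3-methoxyphenyl)propanal (racemic); 4 methyl vinyl ketone
Product: 6 (R)-4-(3-methoxyphenyl)-4-methylcyclohex-2-en-1-one, via keto aldehyde 5 (not isolated)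
Conditions: N-(4-dodecylphenylsulfonyl)pyrrolidine-2-carboxamide (20 mol %, the enantiomer that gives (R)-6), BnNH2 (co-catalyst), 4 Å MS, ClCH2CH2Cl, rt
Reagents that add atoms: none
Why: The pyrrolidine nitrogen of the catalyst condenses with racemic 3 to a trisubstituted enamine, which erases the aldehyde stereocentre, and the acidic sulfonamide N–H binds the carbonyl oxygen of 4 so that the enone reaches one enamine face in the Michael addition that creates the quaternary carbon of keto aldehyde 5. The methyl ketone of 5 then attacks the aldehyde in an amine-promoted aldol condensation, a 6-(enolendo)-exo-trig closure, and loss of water gives the ring C=C of 6. The closest known reaction type is the amine-catalysed asymmetric Michael–aldol (Robinson-type) annulation of 2-arylpropanals with vinyl ketones to 4-aryl-4-methylcyclohexenones. The only new stereocentre, the quaternary carbon, is set by the catalyst alone (enantiofacial control), which is why racemic 3 can be used. The step needs one enamine geometry and one closure regiochemistry: the size and conjugation difference between aryl and methyl favours the enamine with the aryl group trans to nitrogen, and after the Michael step the aldehyde has no α-hydrogen, so only the methyl ketone can serve as aldol donor and only a six-membered ring can form.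

Step 4
Reactants: 6 (R)-4-(3-methoxyphenyl)-4-methylcyclohex-2-en-1-one
Product: 8 (R)-4-(3-methoxyphenyl)-4,6,6-trimethylcyclohex-2-en-1-one, via monomethyl enone 7 (not isolated)
Conditions: LiN(i-Pr)2 (1.1 equiv), THF, −78 °C, then MeI; recool, LiN(i-Pr)2 (1.2 equiv), then MeI, −78 to 0 °C
Reagents that add atoms: iodomethane, CI
Why: Two successive kinetic enolate alkylations with iodomethane must both occur at C6, since C4 is quaternary and the enone has no γ-hydrogen, so C6 is the only enolisable position and the quaternary stereocentre is untouched.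

Step 5
Reactants: 8 (R)-4-(3-methoxyphenyl)-4,6,6-trimethylcyclohex-2-en-1-one
Product: 9 (S)-4-(3-methoxyphenyl)-2,2,4-trimethylcyclohexan-1-one
Conditions: H2 (1 atm), Pd/C, EtOAc, rt
Reagents that add atoms: none
Why: Heterogeneous catalytic hydrogenation saturates the disubstituted conjugated C=C far faster than it attacks the ketone or the anisole ring (the descriptor changes from R to S only because the ring priorities change).

Step 6
Reactants: 9 (S)-4-(3-methoxyphenyl)-2,2,4-trimethylcyclohexan-1-one
Product: 11 (S)-1-methoxy-3-(1,3,3-trimethylcyclohexyl)benzene, via hydrazone 10 (not isolated)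
Conditions: N2H4·H2O, KOH, diethylene glycol, 130 °C then 200 °C
Reagents that add atoms: none
Why: Wolff–Kishner reduction (Huang-Minlon procedure) proceeds by hydrazone formation, deprotonation, tautomerisation and loss of N2, is established for ketones flanked by a gem-dimethyl carbon, and leaves the aryl methyl ether and the non-epimerisable quaternary centre intact.

Step 7
Reactants: 11 (S)-1-methoxy-3-(1,3,3-trimethylcyclohexyl)benzene
Product: 14 3-[(1S)-1,3,3-trimethylcyclohexyl]cyclohex-2-en-1-one, via dienol ether 12 (not isolated), via deconjugated enone 13 (not isolated)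
Conditions: Li, t-BuOH, NH3(l)/THF, −78 to −33 °C; evaporate NH3; then 2 M aq HCl, THF, rt
Reagents that add atoms: water, O
Why: Birch reduction of the 3-alkylanisole protonates the two ring carbons that leave both donor-bearing carbons on double bonds, giving the 2,5-dihydroanisole 12 regioselectively, and aqueous acid hydrolyses the enol ether and moves the remaining C=C into conjugation.

Step 8
Reactants: 15 tert-butyl (2R)-2-hydroxypropanoate
Product: 16 tert-butyl (2R)-2-[(trifluoromethanesulfonyl)oxy]propanoate
Conditions: Tf2O, 2,6-lutidine, CH2Cl2, −78 to 0 °C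
Reagents that add atoms: trifluoromethanesulfonic anhydride, O=S(=O)(OS(=O)(=O)C(F)(F)F)C(F)(F)F
Why: O-Sulfonylation of the secondary alcohol with triflic anhydride and a hindered pyridine base does not touch the stereocentre, so the (R) configuration is retained in the triflate, which is used promptly.

Step 9
Reactants: 14 3-[(1S)-1,3,3-trimethylcyclohexyl]cyclohex-2-en-1-one; 16 tert-butyl (2R)-2-[(trifluoromethanesulfonyl)oxy]propanoate
Product: 18 tert-butyl (2R)-2-{6-oxo-2-[(1S)-1,3,3-trimethylcyclohexyl]cyclohex-1-en-1-yl}propanoate, via deconjugated keto ester 17 (not isolated)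
Conditions: NaN(SiMe3)2 (1.0 equiv), THF, −78 to 0 °C, 1 h; −78 °C, 16 (1.2 equiv), to −20 °C; then DBU (10 mol %), CH2Cl2, rt
Reagents that add atoms: none
Why: Proposed new method: deprotonation and amine-mediated equilibration should give the extended (γ-deprotonated) sodium dienolate of 14, whose α-carbon C2 carries the highest charge density and should displace the triflate of 16 by SN2 with inversion (the (R)-triflate gives the (R)-configured carbon because the new carbon substituent ranks below the ester), after which catalytic DBU returns the ring double bond of 17 to conjugation; the closest known reaction types are the α-alkylation of extended dienolates of 3-substituted cyclohexenones with alkyl halides and the invertive alkylation of imide and β-keto ester enolates with lactate triflates, whose basicity the extended dienolate should roughly match.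

Step 10
Reactants: 18 tert-butyl (2R)-2-{6-oxo-2-[(1S)-1,3,3-trimethylcyclohexyl]cyclohex-1-en-1-yl}propanoate
Product: 19 tert-butyl (2R)-2-{2-[(1S)-1,3,3-trimethylcyclohexyl]-6-[(trimethylsilyl)oxy]cyclohexa-1,5-dien-1-yl}propanoate
Conditions: LiN(i-Pr)2 (1.05 equiv), THF, −78 °C; TMSCl, −78 to 0 °C
Reagents that add atoms: chlorotrimethylsilane, C[Si](C)(C)Cl
Why: Kinetic deprotonation at −78 °C removes the accessible α′-hydrogen at C6 in preference to the γ-hydrogens at C4 and the hindered tertiary ester α-hydrogen, and O-silylation fixes the cross-conjugated enolate as its silyl enol ether.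

Step 11
Reactants: 19 tert-butyl (2R)-2-{2-[(1S)-1,3,3-trimethylcyclohexyl]-6-[(trimethylsilyl)oxy]cyclohexa-1,5-dien-1-yl}propanoate
Product: 20 tert-butyl (2R)-2-{(5S)-5-(hydroxymethyl)-6-oxo-2-[(1S)-1,3,3-trimethylcyclohexyl]cyclohex-1-en-1-yl}propanoate
Conditions: Sc(OTf)3 (10 mol %), chiral 6,6′-bis(1-hydroxy-2,2-dimethylpropyl)-2,2′-bipyridine (12 mol %, the enantiomer that delivers the (5S) product), aq HCHO, DME/H2O, −20 °C
Reagents that add atoms: formaldehyde, C=O
Why: In this catalytic asymmetric Mukaiyama aldol reaction (hydroxymethylation of a silicon enolate) the chiral Sc(OTf)3–bipyridine complex activates aqueous formaldehyde in a chiral pocket and the only nucleophilic carbon, C6, attacks through one face, so the catalyst and not the remote stereocentres sets the (S) configuration.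

Step 12
Reactants: 20 tert-butyl (2R)-2-{(5S)-5-(hydroxymethyl)-6-oxo-2-[(1S)-1,3,3-trimethylcyclohexyl]cyclohex-1-en-1-yl}propanoate
Product: 21 tert-butyl (2R)-2-{(5S)-5-[(formyloxy)methyl]-6-oxo-2-[(1S)-1,3,3-trimethylcyclohexyl]cyclohex-1-en-1-yl}propanoate
Conditions: acetic formic anhydride, pyridine, CH2Cl2, 0 °C
Reagents that add atoms: acetic formic anhydride, CC(=O)OC=O
Why: Acyl transfer from the mixed anhydride occurs at the more electrophilic formyl carbonyl and formylates the primary alcohol at 0 °C with only pyridine as base, which should avoid β-elimination and epimerisation at C6.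

Step 13
Reactants: 21 tert-butyl (2R)-2-{(5S)-5-[(formyloxy)methyl]-6-oxo-2-[(1S)-1,3,3-trimethylcyclohexyl]cyclohex-1-en-1-yl}propanoate
Product: 22 (2R)-2-{(5S)-5-[(formyloxy)methyl]-6-oxo-2-[(1S)-1,3,3-trimethylcyclohexyl]cyclohex-1-en-1-yl}propanoic acid
Conditions: CF3CO2H/CH2Cl2 (1:4), 0 °C
Reagents that add atoms: none
Why: Acidolysis of the tert-butyl ester by the E1 pathway (tert-butyl cation, lost as isobutene) frees the acid under anhydrous conditions that should neither cleave the formate nor enolise the ketone appreciably at 0 °C.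

**Compound list**

1 | 3′-methoxyacetophenone | CC(=O)c1cccc(OC)c1 | starting material
2 | 1-methoxy-3-(1-methoxyprop-1-en-2-yl)benzene (E/Z mixture) | COC=C(C)c1cccc(OC)c1 | intermediate
3 | 2-(3-methoxyphenyl)propanal (racemic) | CC(C=O)c1cccc(OC)c1 | intermediate
4 | methyl vinyl ketone | CC(=O)C=C | starting material
5 | (S)-2-(3-methoxyphenyl)-2-methyl-5-oxohexanal | COc1cccc(c1)[C@@](C)(C=O)CCC(C)=O | intermediate
6 | (R)-4-(3-methoxyphenyl)-4-methylcyclohex-2-en-1-one | COc1cccc(c1)[C@@]1(C)C=CC(=O)CC1 | intermediate
7 | (4R)-4-(3-methoxyphenyl)-4,6-dimethylcyclohex-2-en-1-one (C6 epimers) | COc1cccc(c1)[C@@]1(C)C=CC(=O)C(C)C1 | intermediate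
8 | (R)-4-(3-methoxyphenyl)-4,6,6-trimethylcyclohex-2-en-1-one | COc1cccc(c1)[C@@]1(C)C=CC(=O)C(C)(C)C1 | intermediate
9 | (S)-4-(3-methoxyphenyl)-2,2,4-trimethylcyclohexan-1-one | COc1cccc(c1)[C@@]1(C)CCC(=O)C(C)(C)C1 | intermediate
10 | (S)-[4-(3-methoxyphenyl)-2,2,4-trimethylcyclohexylidene]hydrazine | COc1cccc(c1)[C@@]1(C)CCC(=NN)C(C)(C)C1 | intermediate
11 | (S)-1-methoxy-3-(1,3,3-trimethylcyclohexyl)benzene | COc1cccc(c1)[C@@]1(C)CCCC(C)(C)C1 | intermediate
12 | 1-methoxy-5-[(1S)-1,3,3-trimethylcyclohexyl]cyclohexa-1,4-diene | COC1=CCC=C(C1)[C@@]1(C)CCCC(C)(C)C1 | intermediate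
13 | 3-[(1S)-1,3,3-trimethylcyclohexyl]cyclohex-3-en-1-one | O=C1CCC=C(C1)[C@@]1(C)CCCC(C)(C)C1 | intermediate
14 | 3-[(1S)-1,3,3-trimethylcyclohexyl]cyclohex-2-en-1-one | O=C1C=C(CCC1)[C@@]1(C)CCCC(C)(C)C1 | intermediate
15 | tert-butyl (2R)-2-hydroxypropanoate (tert-butyl (R)-lactate) | C[C@@H](O)C(=O)OC(C)(C)C | starting material
16 | tert-butyl (2R)-2-[(trifluoromethanesulfonyl)oxy]propanoate | C[C@@H](OS(=O)(=O)C(F)(F)F)C(=O)OC(C)(C)C | intermediate
17 | tert-butyl (2R)-2-{2-oxo-6-[(1S)-1,3,3-trimethylcyclohexyl]cyclohex-5-en-1-yl}propanoate (ring C1 epimers) | C[C@@H](C(=O)OC(C)(C)C)C1C(=O)CCC=C1[C@@]1(C)CCCC(C)(C)C1 | intermediate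
18 | tert-butyl (2R)-2-{6-oxo-2-[(1S)-1,3,3-trimethylcyclohexyl]cyclohex-1-en-1-yl}propanoate | C[C@@H](C(=O)OC(C)(C)C)C1=C(CCCC1=O)[C@@]1(C)CCCC(C)(C)C1 | intermediate
19 | tert-butyl (2R)-2-{2-[(1S)-1,3,3-trimethylcyclohexyl]-6-[(trimethylsilyl)oxy]cyclohexa-1,5-dien-1-yl}propanoate | C[C@@H](C(=O)OC(C)(C)C)C1=C(CCC=C1O[Si](C)(C)C)[C@@]1(C)CCCC(C)(C)C1 | intermediate
20 | tert-butyl (2R)-2-{(5S)-5-(hydroxymethyl)-6-oxo-2-[(1S)-1,3,3-trimethylcyclohexyl]cyclohex-1-en-1-yl}propanoate | C[C@@H](C(=O)OC(C)(C)C)C1=C([C@@]2(C)CCCC(C)(C)C2)CC[C@@H](CO)C1=O | intermediate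
21 | tert-butyl (2R)-2-{(5S)-5-[(formyloxy)methyl]-6-oxo-2-[(1S)-1,3,3-trimethylcyclohexyl]cyclohex-1-en-1-yl}propanoate | C[C@@H](C(=O)OC(C)(C)C)C1=C([C@@]2(C)CCCC(C)(C)C2)CC[C@@H](COC=O)C1=O | intermediate
22 | (2R)-2-{(5S)-5-[(formyloxy)methyl]-6-oxo-2-[(1S)-1,3,3-trimethylcyclohexyl]cyclohex-1-en-1-yl}propanoic acid | C[C@@H](C(=O)O)C1=C([C@@]2(C)CCCC(C)(C)C2)CC[C@@H](COC=O)C1=O | target

**Step count and risks**

Total: 13 steps. Longest linear sequence: 12 steps (steps 1–7 and 9–13); step 8 is a one-step side branch.

Step 9 (proposed new method). The C–C bond must form next to the tert-alkyl-bearing carbon with a secondary electrophile, so several processes can compete: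
- O-alkylation or γ-alkylation (C4) of the dienolate;
- base-induced loss of triflic acid from 16;
- proton transfer from the more acidic alkylated ketone 17 to unreacted dienolate, which limits conversion;
- incomplete return of the double bond to conjugation against the strain of the tetrasubstituted alkene.

Fallback, from dienol ether 12 (isolated after the ammonia stage of step 7 instead of being hydrolysed) back to 18: heating 12 with (2R,3E)-pent-3-en-2-ol (lipase resolution of the commercial racemate) and catalytic propanoic acid in xylene at 140 °C should exchange the methoxy group for the allylic alkoxy group with loss of methanol and give the conjugated allyl dienyl ether 1-[(2R,3E)-pent-3-en-2-yloxy]-3-[(1S)-1,3,3-trimethylcyclohexyl]cyclohexa-1,3-diene F1. Under the same conditions F1 should undergo Claisen rearrangement, an intramolecular C–C bond formation that is little affected by the neighbouring tert-alkyl group. With the carbinol methyl group pseudo-equatorial in the transition state, the carbinol configuration is transferred to the new methyl-bearing carbon, giving 2-[(2S,3E)-pent-3-en-2-yl]-3-[(1S)-1,3,3-trimethylcyclohexyl]cyclohex-3-en-1-one F2. Catalytic DBU should conjugate it to 2-[(2S,3E)-pent-3-en-2-yl]-3-[(1S)-1,3,3-trimethylcyclohexyl]cyclohex-2-en-1-one F3. RuCl3 (cat.)/NaIO4 in MeCN/H2O should cleave the electron-rich disubstituted side-chain alkene in preference to the hindered, electron-poor ring alkene and give (2R)-2-{6-oxo-2-[(1S)-1,3,3-trimethylcyclohexyl]cyclohex-1-en-1-yl}propanoic acid F4. tert-Butyl 2,2,2-trichloroacetimidate with catalytic BF3·OEt2 then converts F4 into 18.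

Step 11. Facial selectivity may be poor on a cyclic, cross-conjugated silyl enol ether with a bulky neighbour; protodesilylation in the aqueous medium may outrun the aldol reaction; and the β-hydroxy ketone may epimerise at C6 or dehydrate.

Fallback, from 18 back to 20, with auxiliary control instead of catalyst control: condensation of 18 with (S)-1-amino-2-(methoxymethyl)pyrrolidine (SAMP; cat. TsOH, benzene, reflux) gives the hydrazone tert-butyl (2R)-2-{6-{[(2S)-2-(methoxymethyl)pyrrolidin-1-yl]imino}-2-[(1S)-1,3,3-trimethylcyclohexyl]cyclohex-1-en-1-yl}propanoate F5. LiN(i-Pr)2 in THF forms the chelated azaenolate on the CH2 side, and benzyl chloromethyl ether at −100 to −78 °C should alkylate it on the face set by the auxiliary. By the established model for cyclohexanone hydrazones this should give tert-butyl (2R)-2-{(5R)-5-[(benzyloxy)methyl]-6-{[(2S)-2-(methoxymethyl)pyrrolidin-1-yl]imino}-2-[(1S)-1,3,3-trimethylcyclohexyl]cyclohex-1-en-1-yl}propanoate F6; the enantiomeric auxiliary would be used otherwise. Two-phase aqueous oxalic acid/Et2O cleaves the hydrazone without epimerisation to tert-butyl (2R)-2-{(5S)-5-[(benzyloxy)methyl]-6-oxo-2-[(1S)-1,3,3-trimethylcyclohexyl]cyclohex-1-en-1-yl}propanoate F7. Hydrogenolysis (H2, Pd/C, EtOAc), which should spare the tetrasubstituted enone, returns 20.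

Step 6. Hydrazone formation may be slow at a carbonyl flanked by a gem-dimethyl carbon, azine formation may divert material, and the aryl methyl ether may be partly cleaved in hot alkali.

Fallback, from 9 back to 11, by radical deoxygenation: NaBH4 in MeOH gives (4S)-4-(3-methoxyphenyl)-2,2,4-trimethylcyclohexan-1-ol F8 (carbinol epimers, both usable). NaH, CS2 and then MeI in THF give the xanthate O-[(4S)-4-(3-methoxyphenyl)-2,2,4-trimethylcyclohexyl] S-methyl carbonodithioate F9. Barton–McCombie reduction (Bu3SnH, AIBN, toluene, reflux) returns 11.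

**Further compounds**

F1 | step 9 | 1-[(2R,3E)-pent-3-en-2-yloxy]-3-[(1S)-1,3,3-trimethylcyclohexyl]cyclohexa-1,3-diene | C/C=C/[C@@H](C)OC1=CC(=CCC1)[C@@]1(C)CCCC(C)(C)C1
F2 | step 9 | 2-[(2S,3E)-pent-3-en-2-yl]-3-[(1S)-1,3,3-trimethylcyclohexyl]cyclohex-3-en-1-one (ring C2 epimers) | C[C@@H](/C=C/C)C1C(=O)CCC=C1[C@@]1(C)CCCC(C)(C)C1
F3 | step 9 | 2-[(2S,3E)-pent-3-en-2-yl]-3-[(1S)-1,3,3-trimethylcyclohexyl]cyclohex-2-en-1-one | C[C@@H](/C=C/C)C1=C(CCCC1=O)[C@@]1(C)CCCC(C)(C)C1
F4 | step 9 | (2R)-2-{6-oxo-2-[(1S)-1,3,3-trimethylcyclohexyl]cyclohex-1-en-1-yl}propanoic acid | C[C@@H](C(=O)O)C1=C(CCCC1=O)[C@@]1(C)CCCC(C)(C)C1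
F5 | step 11 | tert-butyl (2R)-2-{6-{[(2S)-2-(methoxymethyl)pyrrolidin-1-yl]imino}-2-[(1S)-1,3,3-trimethylcyclohexyl]cyclohex-1-en-1-yl}propanoate | C[C@@H](C(=O)OC(C)(C)C)C1=C(CCCC1=NN1CCC[C@H]1COC)[C@@]1(C)CCCC(C)(C)C1
F6 | step 11 | tert-butyl (2R)-2-{(5R)-5-[(benzyloxy)methyl]-6-{[(2S)-2-(methoxymethyl)pyrrolidin-1-yl]imino}-2-[(1S)-1,3,3-trimethylcyclohexyl]cyclohex-1-en-1-yl}propanoate | C[C@@H](C(=O)OC(C)(C)C)C1=C([C@@]2(C)CCCC(C)(C)C2)CC[C@@H](COCc2ccccc2)C1=NN1CCC[C@H]1COC
F7 | step 11 | tert-butyl (2R)-2-{(5S)-5-[(benzyloxy)methyl]-6-oxo-2-[(1S)-1,3,3-trimethylcyclohexyl]cyclohex-1-en-1-yl}propanoate | C[C@@H](C(=O)OC(C)(C)C)C1=C([C@@]2(C)CCCC(C)(C)C2)CC[C@@H](COCc2ccccc2)C1=O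
F8 | step 6 | (4S)-4-(3-methoxyphenyl)-2,2,4-trimethylcyclohexan-1-ol (carbinol epimers) | COc1cccc(c1)[C@@]1(C)CCC(O)C(C)(C)C1
F9 | step 6 | O-[(4S)-4-(3-methoxyphenyl)-2,2,4-trimethylcyclohexyl] S-methyl carbonodithioate | COc1cccc(c1)[C@@]1(C)CCC(OC(=S)SC)C(C)(C)C1
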